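Decide first that the yields are not what you read from the earlier runs: read the split between the two products. Both nucleophiles take the same open intermediate, so at any moment other capture product forms over target as S times [second nucleophile]/[first nucleophile].

common to all: first nucleophile 0.0759 M; capture agent 3.45 mM

|  | substrate | second nucleophile | remark | time |
|---|---|---|---|---|
| north-west | 0.046 M | 0.0759 M | run made earlier |  |
| north | 0.10 M | 0.0759 M | run made earlier |  |
| north-east | 0.069 M | 0.11 M | run made earlier |  |
| flask | 0.069 M | 0.0759 M |  | 50 min |

| run | time / min | other capture product / % | target / % |
|---|---|---|---|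
| north-west | 6.00 | 29 | 9 |
| north-west | 12.0 | 35 | 11 |
| north-west | 15.0 | 40 | 12 |
| north-west | 25.0 | 35 | 9 |
| north-west | 30.0 | 36 | 9 |
| north-west | 40.0 | 38 | 12 |
| north | 2.00 | 15 | 4 |
| north | 6.00 | 21 | 6 |
| north | 12.0 | 22 | 4 |
| north | 15.0 | 28 | 9 |
| north | 25.0 | 24 | 3 |
| north | 30.0 | 23 | 8 |
| north | 40.0 | 25 | 5 |
| north-east | 3.00 | 27 | 6 |
| north-east | 6.00 | 28 | 7 |
| north-east | 12.0 | 35 | 4 |
| north-east | 20.0 | 34 | 8 |
| north-east | 40.0 | 36 | 3 |

(scatter of a reading: 2 percentage points)

- percentages count the substrate that a species holds: one self-condensation product counts as two
- what may be going on: substrate <-> open intermediate; first nucleophile + open intermediate -> target; second nucleophile + open intermediate -> other capture product; open intermediate + capture agent -> trapped intermediate; open intermediate -> side product; 2 substrate -> self-condensation product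

- ratio of other capture product to target at 4.0 s
- ratio of other capture product to target at 50 min
- which of other capture product and target there is more of at 50 min

Here S, the selectivity factor 3.67, is the ratio of other capture product to target made at equal nucleophile concentrations, and this value is my own reading, pooled over the north-west and north runs, in each of which the two nucleophiles are charged equally. The north-east run, with more second nucleophile, reads 5.71, where S times its charge ratio gives 5.32. So I expect about 3.67 in the flask, slipping lower as second nucleophile is used.

The forecast gave 4.4 (3.5 to 5.6) at 4.0 s and 3.9 (3.2 to 4.9) at 50 min, with other capture product ahead: “Their ratio therefore reflects competition for it, not equilibration”. Its early value stands above mine.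

The flask gives 3.75 at 4.0 s and 3.35 at 50 min, with 30.8 % of other capture product against 9.20 % of target.

    substrate ⇌ open intermediate (K = 0.0650, k = 0.00450 s⁻¹)
    first nucleophile + open intermediate → target (k = 17.0 M⁻¹ s⁻¹)
    second nucleophile + open intermediate → other capture product (k = 64.0 M⁻¹ s⁻¹)
    open intermediate + capture agent → trapped intermediate (k = 0.150 M⁻¹ s⁻¹)
    open intermediate → side product (k = 0.00180 s⁻¹)
    2 substrate → self-condensation product (k = 0.130 M⁻¹ s⁻¹)

In this flask at 1.38 min, when half of the turnover of the step from substrate to open intermediate is done, the open intermediate goes to other capture product 3.4 times as fast as to target, while S gives 3.67 on the charges and 2.88 on what remains at 50 min. In the neighbour flask charged with 0.019 M of second nucleophile, S times the charge ratio gives 0.920, and that flask shows 0.933 at 4.0 s.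

The earlier runs and the new flask are calculated with constants of no real substance, and the scatter is random.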